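Assumption: the target is drawn as the free bis(hydrogen sulfate), so sulfate monoesters are written and counted in this acid form throughout; in the flask they would be sodium or ammonium salts, protonated only at the very end on an acidic ion exchanger.

## Structural features

The target is a flavonol, a 4H-chromen-4-one in which the benzo ring A is fused to the pyranone ring C along C4a–C8a, and ring C carries ring B, a 3-hydroxy-4-methoxyphenyl group, at C2. Five oxygens sit on this skeleton: hydrogen sulfate esters on O3 and O7, free phenols at C5 and C3', and a methyl ether at C4'. There is no stereocenter and no stereogenic double bond, so no stereocenters stand next to each other; the problem is one of regiochemistry and of the order of events. The fragile groups are the two sulfate monoesters: they hydrolyse in acid (the one on O3 is the ester of an enol next to a carbonyl) and they turn every intermediate into a water-soluble salt, so they must come late and see only neutral or basic conditions afterwards. The real difficulty is to tell four hydroxyls of the parent flavonol apart, since O3 and O7 must be sulfated and O5 and O3' must not. O5 is set apart by its hydrogen bond to the C4 carbonyl, whereas O3' has no such handle and needs a protecting group that can be removed last without acid. The key step exploits the position of C4, a carbonyl carbon between C4a of ring A and the C3=C2–aryl unit, with O1 ortho to C4a: C4 can be supplied as carbon monoxide between an aryl iodide carbon and a terminal alkyne carbon, and the ortho oxygen then closes ring C on C2.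

## Logic of the disconnections

**16 from 15.** No skeletal bond is cut; backward, O3' receives a benzyl group, so the forward step cleaves the O3'–CH2 bond. This comes last because O3' must stay covered while O3 and O7 are sulfated, and because hydrogenolysis is the one deprotection that runs in neutral medium. The gain is that 15 has a single free phenol, the hydrogen-bonded one at C5. The forward step must remove the benzyl group without touching two sulfate esters or the C2=C3 bond.

**15 from 14.** The two O–S bonds at O3 and O7 are cut. The sulfate monoesters are the most fragile and most polar groups, so they are removed first in the backward direction. The gain is a neutral triol that can be chromatographed. The forward step must sulfate two of three hydroxyls and leave the 5-hydroxyl alone; the hydrogen bond from O5–H to the C4 carbonyl is relied on for this.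

**14 from 13.** Backward, O5 and O7 receive methoxymethyl groups; forward, two O–CH2 acetal bonds are cleaved. Both phenols must be masked during the strongly basic functionalisation of C3 and during the key step, and one acid treatment frees both at once. The gain is a fully protected ring A. The acid must spare the benzyl ether at O3' and the methyl ether at O4'.

**13 from 10.** The C3–O bond is cut. C3 originates from the terminal alkyne carbon of the key step and cannot carry oxygen through it, so the hydroxyl is added after cyclisation. The gain is the plain flavone 10, the direct product of the key step. The forward step must find C3–H among aromatic and benzylic C–H bonds; it is the only vinylic hydrogen next to the carbonyl and the most acidic toward an amide base.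

**10 from 3, 6 and 7.** Three bonds are cut: O1–C2, C4–C3 and C4–C4a.
- Ring C disappears and the skeleton falls into an iodophenol, an arylalkyne and 7; forward, the sequence passes through 8 and 9.
- The gain is the largest of the route: two simple benzene derivatives and a gas.
- The forward step demands CO insertion before alkynylation, 6-endo closure by the phenol, and a single free hydroxyl in 3.
- The atom mapping was checked and is consistent. The iodine-bearing carbon of 3 becomes C4a, its hydroxyl oxygen O1, and its two acetal ethers O5 and O7. In 6 the methoxy group is para and the benzyloxy group meta to the ethynyl carbon, as C4' and C3' require.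
- The protecting pattern of 3 is kept as two acetals and one free hydroxyl. Acetals survive amine, CO, palladium and amide base, fall together in one acid step, and leave the benzyl ether of ring B as the only group for the final neutral hydrogenolysis.

**3 from 2, and 2 from 1.** First the C–I bond at the future C4a is cut, then two O–CH2 bonds. The gain is a symmetric, very cheap triol. Two weak points lie here, and the design answers them as follows.
- Site of iodination: the wanted carbon (between hydroxyl and acetal ether) and the unwanted one (between the two acetal ethers) each have two ortho oxygens and one para oxygen. The free phenol is therefore iodinated under neutral, acid-free conditions at low temperature, where the smaller hydroxyl neighbour and its hydrogen bond to the reagent should favour the wanted carbon.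
- Double protection of a symmetric triol is statistical. A separable mixture is accepted because 1 is cheap and the mono-ether can be resubmitted.

**6 from 4 and 5.** The bond between the two alkyne carbons is cut; the terminal carbon comes from 5 and the internal one is the formyl carbon of 4. The gain is a commercial aldehyde that already carries the 3'-benzyl and 4'-methyl ethers. The forward step needs only mild base, which both ethers tolerate.

## Other disconnections considered

**Alternative 1:** The cut falls on O1–C8a and C4–C4a. Ring A would come from an aryne, and the C2–C3–C4 chain, already carrying the C3 oxygen, from the alkoxycinnamic acid A3.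
- Forward key step: a fluoride source would remove the silyl group of the silylaryl triflate A2. The aryne set free would take up the carboxylate oxygen of A3 at the carbon remote from the neighbouring MOM ether. The aryl anion, now next to that ether, would attack the acyl carbon, and opening of the four-membered intermediate would move the acyl group from oxygen to carbon, leaving the ortho-hydroxyaryl ketone A1.
- In its favour: no transition metal and no pressurised gas. The C3 oxygen is in place from the start, which is a real advantage over the chosen plan, where it is introduced by C–H functionalisation after ring closure. The orientation of the addition is set by the inductive pull of the flanking alkoxy group, which should be as dependable as fixing the site with an iodine atom; on ring A regiochemistry the two plans are equal.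
- Against it here: the step closes no ring. A1 would still need a 6-endo oxa-Michael closure onto an alpha-alkoxy enone and a dehydrogenation to reach the flavonol level, and the usual oxidative closures release acid that endangers MOM ethers. A3 is itself a proton source, so plain O-arylation (protonation of the aryl anion before acyl transfer) would compete. A2 would need several steps from 1 (halogenation, silylation, triflation) that meet the same ortho-functionalisation question as 3 and then add to it. A3 needs an olefination of its own.
- Comparison: structurally the alternative brings in more correctly placed oxygen. Mechanistically it trades a catalytic cycle with a gas for a stoichiometric, metal-free cascade of comparable plausibility. In step economy it should lose by an estimated three to four steps, because fragment union and ring closure are separate operations and the aryne precursor is long.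

**Alternative 2:** The cut falls on C8–C8a and C4a–C5. Ring C would be present first and ring A would be built onto it.
- Forward key step: the electron-rich diene A6 would add across the C5=C6 bond (pyranone numbering) of the sulfinylpyranone A5. Its nucleophilic CH2 end would bond to the carbon next to the ring oxygen and its ketene-acetal end to the sulfinyl-bearing carbon. Syn elimination of the sulfenic acid, 1,4-loss of the alkoxy group as its alcohol and loss of the silyl groups would aromatise the new ring to A4.
- In its favour: ring A would appear with both hydroxyls free and in the 5,7-pattern dictated by the diene, with no protecting group on ring A, which is better than the chosen plan on that point. The C3 oxygen is already present. A4 would reach 14 of the chosen route by one acid treatment, so the end game would be the same.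
- Against it here: 4-pyranones are reluctant dienophiles (vinylogous esters with some aromatic stabilisation), so the step would depend wholly on the sulfinyl group. A5 is a tetrasubstituted pyranone carrying ring B, the C3 acetal ether and a sulfoxide; its assembly, sulfenylation and oxidation would take more steps than the whole front end of the chosen route. A6 is moisture-sensitive.
- Comparison: on regiocontrol the two plans are equal in principle (polarised diene against position of iodine). On protecting-group economy of ring A the alternative is better. On precedent for this substitution pattern and on step count the chosen plan is better, since it makes ring C and joins all fragments in one operation.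

**Alternative 3:** The cut removes C5–C6, C7–C8 and C4a–C5, with C8–C8a formed by the preceding migration; again ring C is made first.
- Forward key step: irradiation of the pyranonyl diazoketone A8 would trigger a Wolff rearrangement to a vinylketene, which would add the siloxyalkyne A9 in a [2+2] sense. A 4π opening of the cyclobutenone to a dienylketene, a 6π closure onto the pyranone double bond and tautomerisation would give ring A as the 5-phenol A7.
- In its favour: the regiochemistry is built into the pericyclic sequence. Ring A would emerge with O5 free and O7 as a silyl ether, differentiated exactly as the sulfation requires; this is better than the chosen plan, where that differentiation rests on the hydrogen bond of the 5-hydroxyl alone. The C3 oxygen is on board, and neither 7 nor palladium is needed.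
- Against it here: A8 would require a pyranonecarboxylic acid carrying ring B and the C3 acetal ether, followed by activation and a hazardous diazoketone-forming step. The 6π closure must engage a double bond of an aromatic-like pyranone. Photolysis must be selective for the diazoketone beside a strongly absorbing 2-arylpyranone. A9 is sensitive and must be made fresh.
- Comparison: structurally this alternative would deliver the best-differentiated ring A of the four plans. Mechanistically it sets a cascade of four pericyclic events against one catalytic three-component coupling; both have precedent in their classes, but the cascade is untried on a pyranone of this kind. In step economy it is the longest, and A7 would still need two deprotections to join the chosen route at 14.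

Key step: step 4

## Route

Step 1
Reactants: 1 phloroglucinol (benzene-1,3,5-triol)
Product: 2 3,5-bis(methoxymethoxy)phenol
Conditions: MOMCl (2.1 equiv), i-Pr2NEt (2.5 equiv), DMF, 0 °C → rt; chromatography
Reagents that add atoms: chloromethyl methyl ether (MOMCl), COCCl
Why: Williamson-type O-alkylation of the phenol with the oxocarbenium-like chloromethyl ether under amine base. With two equivalents the bis-ether should be the main component of a statistical mixture; the mono-ether can be resubmitted.

Step 2
Reactants: 2 3,5-bis(methoxymethoxy)phenol
Product: 3 2-iodo-3,5-bis(methoxymethoxy)phenol
Conditions: NIS (1.0 equiv), CH2Cl2, −40 → 0 °C, dark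
Reagents that add atoms: N-iodosuccinimide (NIS), O=C1CCC(=O)N1I
Why: Electrophilic aromatic iodination under neutral conditions that leave the acetals intact. C2 and C4 are electronically alike, but C4 is shielded by two MOM ethers, whereas C2 has the small hydroxyl as neighbour, which can hydrogen-bond to the reagent and deliver iodine to its own ortho position. One equivalent at low temperature should limit double iodination.

Step 3
Reactants: 4 3-benzyloxy-4-methoxybenzaldehyde; 5 dimethyl (1-diazo-2-oxopropyl)phosphonate
Product: 6 2-benzyloxy-4-ethynyl-1-methoxybenzene
Conditions: K2CO3 (2 equiv), MeOH, 0 °C → rt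
Reagents that add atoms: none
Why: Ohira–Bestmann homologation: methanolysis of 5 releases the diazomethylphosphonate anion, which adds to the non-enolisable aldehyde, loses dimethyl phosphate and then N2 with a 1,2-shift to give the terminal alkyne. The benzyl and methyl ethers are inert to K2CO3 in MeOH.

Step 4
Reactants: 3 2-iodo-3,5-bis(methoxymethoxy)phenol; 6 2-benzyloxy-4-ethynyl-1-methoxybenzene (1.3 equiv); 7 carbon monoxide
Product: 10 3'-benzyloxy-4'-methoxy-5,7-bis(methoxymethoxy)flavone, via ortho-hydroxyaryl ynone 8 (not isolated), via diethylamino enaminone 9 (not isolated)
Conditions: PdCl2(PPh3)2 (5 mol %), CO (20 bar), Et2NH (solvent), 120 °C, autoclave, no copper salt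
Reagents that add atoms: none
Why: The divalent palladium precatalyst is reduced in the amine/CO medium to zerovalent palladium, which inserts into the C–I bond of 3; 7 then inserts to give an aroylpalladium iodide. Diethylamine deprotonates the palladium-bound alkyne 6 and reductive elimination gives ynone 8, forming C4a–C4 and C4–C3. Diethylamine adds to the β-carbon of 8 to give enaminone 9, and the ortho phenol displaces the amine at that carbon by addition–elimination, forming O1–C2. The closest known reaction type is the palladium-catalysed carbonylative Sonogashira annulation of 2-iodophenols with terminal arylacetylenes and CO in a secondary amine, which gives flavones. Ring C closes in the 6-endo mode (6-endo-dig counted on 8, 6-endo-trig on 9). No stereocenter is formed. Two selectivities are needed: carbonylative over direct coupling, which CO pressure, the absence of copper and the ready CO insertion into the electron-rich, doubly ortho-substituted arylpalladium should secure; and 6-endo over 5-exo closure, which the secondary amine secures because in 9 the carbon β to the carbonyl is the only electrophilic site within reach of the phenol oxygen. Only one hydroxyl of 3 is free and it stands ortho to iodine, so the oxygen that closes the ring is unambiguous.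

Step 5
Reactants: 10 3'-benzyloxy-4'-methoxy-5,7-bis(methoxymethoxy)flavone
Product: 13 3'-benzyloxy-3-hydroxy-4'-methoxy-5,7-bis(methoxymethoxy)flavone, via 3-lithioflavone 11 (not isolated), via flavon-3-yl dimethyl boronate 12 (not isolated)
Conditions: LiN(i-Pr)2 (1.3 equiv), THF, −78 °C; B(OMe)3 (2 equiv), −78 → 0 °C; AcOH, 30 % aq. H2O2, 0 °C → rt
Reagents that add atoms: hydrogen peroxide, OO
Why: Lithiation–borylation–oxidation, the known route from flavones to flavonols: the amide base removes the vinylic C3–H next to the carbonyl to give 11, trimethyl borate traps it as 12, and peroxide replaces boron by oxygen at the same carbon. At −78 °C the amide should neither metalate next to the MOM ethers nor touch the benzyl ether, and prompt borate trapping should outrun opening of ring C.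

Step 6
Reactants: 13 3'-benzyloxy-3-hydroxy-4'-methoxy-5,7-bis(methoxymethoxy)flavone
Product: 14 3'-benzyloxy-3,5,7-trihydroxy-4'-methoxyflavone
Conditions: 3 M aq. HCl, MeOH/THF, 50 °C
Reagents that add atoms: none
Why: Acid-catalysed cleavage of the two MOM acetals by transacetalisation to methanol. The benzyl and methyl aryl ethers and the flavonol core are stable to dilute HCl at this temperature.

Step 7
Reactants: 14 3'-benzyloxy-3,5,7-trihydroxy-4'-methoxyflavone
Product: 15 3'-benzyloxy-5-hydroxy-4'-methoxyflavone-3,7-diyl bis(hydrogen sulfate)
Conditions: SO3·NMe3 (6 equiv), NEt3, DMF, 50 °C; then cation-exchange resin in the Na+ form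
Reagents that add atoms: sulfur trioxide–trimethylamine complex, C[N+](C)(C)S(=O)(=O)[O-]
Why: O-Sulfation of phenols with an amine–SO3 complex: the 7-hydroxyl (the most acidic, conjugated with C4=O) and the enolic 3-hydroxyl should react. The 5-hydroxyl is held in a six-membered hydrogen bond to C4=O and is the least nucleophilic hydroxyl of a flavonol, and O3' is blocked by benzyl. Exchange to the sodium salt removes amines that would slow the next step.

Step 8
Reactants: 15 3'-benzyloxy-5-hydroxy-4'-methoxyflavone-3,7-diyl bis(hydrogen sulfate)
Product: 16 5-hydroxy-2-(3-hydroxy-4-methoxyphenyl)-4-oxo-4H-chromene-3,7-diyl bis(hydrogen sulfate)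
Conditions: H2 (1 bar), Pd/C (10 wt % palladium on carbon), MeOH/H2O, rt; then cation-exchange resin in the H+ form, 0 °C
Reagents that add atoms: none
Why: Catalytic hydrogenolysis of the benzyl aryl ether under neutral conditions, which aryl sulfate salts tolerate. The tetrasubstituted C2=C3 bond of the pyranone should not be reduced at 1 bar, and the brief cold contact with the acidic resin only protonates the sulfates to the form in which 16 is drawn.

## Compound list

1 | phloroglucinol (benzene-1,3,5-triol) | Oc1cc(O)cc(O)c1 | starting material
2 | 3,5-bis(methoxymethoxy)phenol | COCOc1cc(O)cc(OCOC)c1 | intermediate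
3 | 2-iodo-3,5-bis(methoxymethoxy)phenol | COCOc1cc(O)c(I)c(OCOC)c1 | intermediate
4 | 3-benzyloxy-4-methoxybenzaldehyde | COc1ccc(C=O)cc1OCc1ccccc1 | starting material
5 | dimethyl (1-diazo-2-oxopropyl)phosphonate | COP(=O)(OC)C(=[N+]=[N-])C(C)=O | starting material
6 | 2-benzyloxy-4-ethynyl-1-methoxybenzene | C#Cc1ccc(OC)c(OCc2ccccc2)c1 | intermediate
7 | carbon monoxide | [C-]#[O+] | starting material
8 | 3-(3-benzyloxy-4-methoxyphenyl)-1-[2-hydroxy-4,6-bis(methoxymethoxy)phenyl]prop-2-yn-1-one (not isolated) | COCOc1cc(O)c(C(=O)C#Cc2ccc(OC)c(OCc3ccccc3)c2)c(OCOC)c1 | intermediate
9 | 3-(3-benzyloxy-4-methoxyphenyl)-3-(diethylamino)-1-[2-hydroxy-4,6-bis(methoxymethoxy)phenyl]prop-2-en-1-one (not isolated; double-bond geometry not fixed, either isomer closes) | CCN(CC)C(=CC(=O)c1c(O)cc(OCOC)cc1OCOC)c1ccc(OC)c(OCc2ccccc2)c1 | intermediate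
10 | 3'-benzyloxy-4'-methoxy-5,7-bis(methoxymethoxy)flavone; 2-(3-benzyloxy-4-methoxyphenyl)-5,7-bis(methoxymethoxy)-4H-chromen-4-one | COCOc1cc(OCOC)c2c(c1)oc(-c1ccc(OC)c(OCc3ccccc3)c1)cc2=O | intermediate
11 | 3-lithio derivative of 10 (not isolated) | COCOc1cc(OCOC)c2c(c1)oc(-c1ccc(OC)c(OCc3ccccc3)c1)c([Li])c2=O | intermediate
12 | dimethyl [2-(3-benzyloxy-4-methoxyphenyl)-5,7-bis(methoxymethoxy)-4-oxo-4H-chromen-3-yl]boronate (not isolated) | COCOc1cc(OCOC)c2c(c1)oc(-c1ccc(OC)c(OCc3ccccc3)c1)c(B(OC)OC)c2=O | intermediate
13 | 3'-benzyloxy-3-hydroxy-4'-methoxy-5,7-bis(methoxymethoxy)flavone | COCOc1cc(OCOC)c2c(c1)oc(-c1ccc(OC)c(OCc3ccccc3)c1)c(O)c2=O | intermediate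
14 | 3'-benzyloxy-3,5,7-trihydroxy-4'-methoxyflavone | COc1ccc(-c2oc3cc(O)cc(O)c3c(=O)c2O)cc1OCc1ccccc1 | intermediate
15 | 3'-benzyloxy-5-hydroxy-4'-methoxyflavone-3,7-diyl bis(hydrogen sulfate) | COc1ccc(-c2oc3cc(OS(=O)(=O)O)cc(O)c3c(=O)c2OS(=O)(=O)O)cc1OCc1ccccc1 | intermediate
16 | 5-hydroxy-2-(3-hydroxy-4-methoxyphenyl)-4-oxo-4H-chromene-3,7-diyl bis(hydrogen sulfate) | COc1ccc(-c2oc3cc(OS(=O)(=O)O)cc(O)c3c(=O)c2OS(=O)(=O)O)cc1O | target

## Step count and least certain steps

Total step count: 8. Longest linear sequence: 7 steps (steps 1, 2, 4, 5, 6, 7 and 8, from 1 to 16); step 3 supplies the alkyne branch.

**Step 4 (key step).**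
- What may go wrong: coupling of the arylpalladium with the alkyne before CO insertion, followed by closure to a benzofuran; capture of the aroylpalladium by diethylamine; reductive loss of iodine from the hindered, electron-rich iodide; or 5-exo closure of the phenol.
- Fallback: it separates bond formation from ring closure and keeps the phenol masked while palladium is present. It sets out from 3, which is acetylated (Ac2O, pyridine) to 2-iodo-3,5-bis(methoxymethoxy)phenyl acetate F1. Carbonylative Sonogashira coupling of F1 with 6 and 7 under non-cyclising conditions (PdCl2(PPh3)2, NEt3, CO 1 bar, THF, rt) should give the isolable ynone 2-[3-(3-benzyloxy-4-methoxyphenyl)prop-2-ynoyl]-3,5-bis(methoxymethoxy)phenyl acetate F2. Et2NH in EtOH then removes the acetate by aminolysis, forms the enaminone and closes ring C, and the route is rejoined at 10.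

**Step 2.**
- What may go wrong: iodination at the ring carbon para to the hydroxyl, between the two MOM ethers, and double iodination, because all three free ring positions are activated by three oxygens.
- Fallback: it replaces electrophilic substitution by directed ortho-metalation. It sets out from 2, which is carbamoylated (ClC(O)NEt2, K2CO3, MeCN) to 3,5-bis(methoxymethoxy)phenyl diethylcarbamate F3. Lithiation (sec-BuLi, TMEDA, THF, −78 °C) should take place at the carbon between the carbamate and a MOM ether, where the strongest director and a second director cooperate. Quenching with I2 at that temperature gives 2-iodo-3,5-bis(methoxymethoxy)phenyl diethylcarbamate F4. Hydrolysis of the carbamate (NaOH, EtOH/H2O, reflux) rejoins the route at 3.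

**Step 5.**
- What may go wrong: opening of ring C by β-elimination of the O1 phenoxide from the C3 anion if the temperature rises before borate trapping; incomplete borylation; or metalation next to a MOM ether.
- Fallback: it avoids carbanions altogether. It sets out from 10, which is epoxidised with dimethyldioxirane (acetone/CH2Cl2, 0 °C) to the racemic 2,3-epoxide 1a-(3-benzyloxy-4-methoxyphenyl)-4,6-bis(methoxymethoxy)-1a,7a-dihydro-7H-oxireno[2,3-b]chromen-7-one F5. Catalytic p-TsOH in CH2Cl2 opens the epoxide at C2 to a cation stabilised by O1 and ring B, and loss of the C3 proton gives the flavonol, rejoining the route at 13.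

**Step 7.**
- What may go wrong: incomplete sulfation of the hydrogen-bonded 3-hydroxyl, or partial sulfation of the 5-hydroxyl when the reaction is forced, leading to mixtures of very polar salts that resist separation.
- Fallback: it uses protected sulfate diesters. It sets out from 14, which is treated with 2,2,2-trichloroethyl chlorosulfate (NEt3, DMAP, THF, 0 °C → rt) to give the neutral, chromatographable 3'-benzyloxy-5-hydroxy-4'-methoxyflavone-3,7-diyl bis(2,2,2-trichloroethyl sulfate) F6. Reductive removal of the trichloroethyl groups (Zn, HCO2NH4, MeOH, rt) leaves the benzyl ether in place and rejoins the route at 15.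

## Further compounds

F1 | step 4 | 2-iodo-3,5-bis(methoxymethoxy)phenyl acetate | CC(=O)Oc1cc(OCOC)cc(OCOC)c1I
F2 | step 4 | 2-[3-(3-benzyloxy-4-methoxyphenyl)prop-2-ynoyl]-3,5-bis(methoxymethoxy)phenyl acetate | CC(=O)Oc1cc(OCOC)cc(OCOC)c1C(=O)C#Cc1ccc(OC)c(OCc2ccccc2)c1
F3 | step 2 | 3,5-bis(methoxymethoxy)phenyl diethylcarbamate | CCN(CC)C(=O)Oc1cc(OCOC)cc(OCOC)c1
F4 | step 2 | 2-iodo-3,5-bis(methoxymethoxy)phenyl diethylcarbamate | CCN(CC)C(=O)Oc1cc(OCOC)cc(OCOC)c1I
F5 | step 5 | 1a-(3-benzyloxy-4-methoxyphenyl)-4,6-bis(methoxymethoxy)-1a,7a-dihydro-7H-oxireno[2,3-b]chromen-7-one (racemic; the epoxide is necessarily cis-fused) | COCOc1cc(OCOC)c2c(c1)OC1(c3ccc(OC)c(OCc4ccccc4)c3)OC1C2=O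
F6 | step 7 | 3'-benzyloxy-5-hydroxy-4'-methoxyflavone-3,7-diyl bis(2,2,2-trichloroethyl sulfate) | COc1ccc(-c2oc3cc(OS(=O)(=O)OCC(Cl)(Cl)Cl)cc(O)c3c(=O)c2OS(=O)(=O)OCC(Cl)(Cl)Cl)cc1OCc1ccccc1
A1 | alternative 1 | (Z)-3-(3-benzyloxy-4-methoxyphenyl)-1-[2-hydroxy-4,6-bis(methoxymethoxy)phenyl]-2-(methoxymethoxy)prop-2-en-1-one | O=C(c1c(O)cc(OCOC)cc1OCOC)/C(OCOC)=C/c1ccc(OC)c(OCc2ccccc2)c1
A2 | alternative 1 | 3,5-bis(methoxymethoxy)-2-(trimethylsilyl)phenyl trifluoromethanesulfonate | C[Si](C)(C)c1c(OCOC)cc(OCOC)cc1OS(=O)(=O)C(F)(F)F
A3 | alternative 1 | (Z)-3-(3-benzyloxy-4-methoxyphenyl)-2-(methoxymethoxy)prop-2-enoic acid | OC(=O)/C(OCOC)=C/c1ccc(OC)c(OCc2ccccc2)c1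
A4 | alternative 2 | 3'-benzyloxy-5,7-dihydroxy-4'-methoxy-3-(methoxymethoxy)flavone | COCOc1c(-c2ccc(OC)c(OCc3ccccc3)c2)oc2cc(O)cc(O)c2c1=O
A5 | alternative 2 | 2-(3-benzyloxy-4-methoxyphenyl)-3-(methoxymethoxy)-5-(phenylsulfinyl)-4H-pyran-4-one (racemic at sulfur) | COCOc1c(-c2ccc(OC)c(OCc3ccccc3)c2)occ(S(=O)c2ccccc2)c1=O
A6 | alternative 2 | 1-methoxy-1,3-bis(trimethylsilyloxy)buta-1,3-diene (geometry of the C1=C2 bond not defined) | COC(O[Si](C)(C)C)=CC(=C)O[Si](C)(C)C
A7 | alternative 3 | 3'-benzyloxy-5-hydroxy-4'-methoxy-3-(methoxymethoxy)-7-(triisopropylsilyloxy)flavone | CC(C)[Si](Oc1cc(O)c2c(c1)oc(-c1ccc(OC)c(OCc3ccccc3)c1)c(OCOC)c2=O)(C(C)C)C(C)C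
A8 | alternative 3 | 1-[6-(3-benzyloxy-4-methoxyphenyl)-5-(methoxymethoxy)-4-oxo-4H-pyran-2-yl]-2-diazoethan-1-one | [N-]=[N+]=CC(=O)c1cc(=O)c(OCOC)c(-c2ccc(OC)c(OCc3ccccc3)c2)o1
A9 | alternative 3 | (ethynyloxy)triisopropylsilane | C#CO[Si](C(C)C)(C(C)C)C(C)C
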